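**Plan**

1. Eudesmane numbering is used. Ring A is C5–C6–C7–C8–C9–C10 (OAc on C6, isopropyl on C7) and ring B is C10–C1–C2–C3–C4–C5 (Br on C1, OH/CH3 on C4). C5 lies between the oxygen-bearing C4 and C6 and is bonded to the quaternary C10, so the C5–C10 bond can be made by a semipinacol 1,2-shift of C10 from C6 to C5.
2. Retrosynthesis: C6–OAc ⇒ C6 ketone; C7–isopropyl ⇒ C7=C11 enone. Cutting C5–C10 and re-bonding C10 to C6 gives a cis-fused hydroazulene (cyclopentane C6–C7–C8–C9–C10, cycloheptane C10–C1–C2–C3–C4–C5–C6) that carries an all-cis 4,5,6-triol 5-mesylate.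
3. The triol comes from the C4=C5 alkene (cut C4–O, C5–O) and the cycloheptene from cutting C5–C6 (alkenyllithium onto a cyclopentanone). The bromo cyclopentanone comes from cutting C9–C10 and C1–Br (bromonium ring expansion of an alkenylcyclobutanol), which comes from cyclobutanone and a (Z)-alkenyl iodide.
4. Forward: the chain C10=C1–C2–C3–C4=C5 is assembled first. Cyclobutane (C6–C9) → cyclopentanone → seven-membered ring closed on C6 → one 1,2-shift turns the 5/7 bicycle into rings A and B → C7 and C6 are adjusted, acetate last.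
5. Stereochemistry: C1/C10 from anti addition across the (Z)-alkene under a chiral bromination catalyst; the cis ring fusion at C6 from the tether; C4 and C5 from hydroxyl-directed OsO4; C5 (trans-decalin) by inversion in the shift; C7 by axial protonation; C6 by hydride delivered from the 4-hydroxyl.

Key step: step 10

Remark: atom numbers C1–C11 are those of the plan; alpha/beta refer to the faces of the final decalin (C10 methyl = beta).
Assumption: the catalyst of step 5 is taken from the pseudoenantiomeric pair (DHQD)2PHAL/(DHQ)2PHAL, whichever delivers the (R,R) series drawn.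

**Route**

Step 1
Reactants: 1 2-(2-bromoethyl)-1,3-dioxolane; 2 propyne
Product: 5 2-[(3Z)-4-bromo-3-methylbut-3-en-1-yl]-1,3-dioxolane, via Grignard reagent [2-(1,3-dioxolan-2-yl)ethyl]magnesium bromide 3 (not isolated), via alkenylcopper [(1Z)-4-(1,3-dioxolan-2-yl)-2-methylbut-1-en-1-yl]copper 4 (not isolated)
Conditions: Mg, THF, 25 °C; CuBr·SMe2, Et2O/Me2S, −45 °C; 2, −25 °C; NBS, −40 to 0 °C; aq. NH4Cl
Reagents that add atoms: N-bromosuccinimide, O=C1CCC(=O)N1Br
Why: The Normant carbocupration adds the alkyl group and copper syn across propyne with copper on the terminal carbon, and bromination of the alkenyl–copper bond by NBS should go with retention, which fixes the (Z)-trisubstituted alkenyl bromide (future C4=C5, Br on C5).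

Step 2
Reactants: 5 2-[(3Z)-4-bromo-3-methylbut-3-en-1-yl]-1,3-dioxolane
Product: 6 (4Z)-5-bromo-4-methylpent-4-enal
Conditions: PPTS (cat.), acetone/H2O, 60 °C
Reagents that add atoms: water, O
Why: Acid-catalysed acetal hydrolysis frees the aldehyde (future C1) and leaves the alkenyl bromide untouched.

Step 3
Reactants: 6 (4Z)-5-bromo-4-methylpent-4-enal; 7 ethyltriphenylphosphonium iodide
Product: 11 (2Z,6Z)-7-bromo-2-iodo-6-methylhepta-2,6-diene, via ethylidenetriphenylphosphorane 8 (not isolated), via (1-iodoethyl)triphenylphosphonium iodide 9 (not isolated), via (1-iodoethylidene)triphenylphosphorane 10 (not isolated)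
Conditions: 7, n-BuLi, THF, 0 °C; I2, −78 °C; NaN(SiMe3)2, −78 °C; then 6, −78 to −20 °C
Reagents that add atoms: iodine, II
Why: The Wittig reaction of the alpha-iodo ylide (iodo-olefination of the Stork–Zhao type with an ethylidene ylide) should give the (Z)-2-iodoalk-2-ene, iodine cis to the chain, under kinetic control, which later places C6 and C2 cis on the C10=C1 alkene.

Step 4
Reactants: 11 (2Z,6Z)-7-bromo-2-iodo-6-methylhepta-2,6-diene; 12 cyclobutanone
Product: 14 1-[(2Z,6Z)-7-bromo-6-methylhepta-2,6-dien-2-yl]cyclobutan-1-ol, via alkenyllithium [(2E,6Z)-7-bromo-6-methylhepta-2,6-dien-2-yl]lithium 13 (not isolated)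
Conditions: t-BuLi (2.0 equiv), Et2O, −78 °C; 12, −78 °C; aq. NH4Cl
Reagents that add atoms: none
Why: Iodine–lithium exchange with t-BuLi is much faster at the alkenyl iodide than at the alkenyl bromide and keeps the alkene geometry, and the alkenyllithium then adds to the carbonyl group of cyclobutanone (1,2-addition).

Step 5
Reactants: 14 1-[(2Z,6Z)-7-bromo-6-methylhepta-2,6-dien-2-yl]cyclobutan-1-ol
Product: 15 (2R)-2-[(1R,4Z)-1,5-dibromo-4-methylpent-4-en-1-yl]-2-methylcyclopentan-1-one
Conditions: NBS (1.1 equiv), (DHQD)2PHAL (10 mol %), toluene/CHCl3, −40 °C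
Reagents that add atoms: N-bromosuccinimide, O=C1CCC(=O)N1Br
Why: Proposed new method: the cinchona catalyst is expected to bind the cyclobutanol hydroxyl by hydrogen bonding and to pass Br+ from NBS to one face of the trisubstituted alkene, after which the strained ring bond C6–C9 migrates to C10 anti to the bromonium ion (semipinacol ring expansion), so that the (Z)-alkene geometry fixes the relative configuration of C1 and C10 and the catalyst the absolute one, the electron-poor alkenyl bromide staying inert; the closest known reaction types are the NBS-induced ring expansion of 1-alkenylcyclobutanols to 2-(1-bromoalkyl)cyclopentanones and the catalytic asymmetric halogenation/semipinacol rearrangement of aryl-substituted alkenylcyclobutanols, which has not been shown for an alkene carrying only alkyl groups.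

Step 6
Reactants: 15 (2R)-2-[(1R,4Z)-1,5-dibromo-4-methylpent-4-en-1-yl]-2-methylcyclopentan-1-one; 16 acetone
Product: 19 (2R)-2-[(1R,4Z)-1,5-dibromo-4-methylpent-4-en-1-yl]-2-methyl-5-(propan-2-ylidene)cyclopentan-1-one, via aldol adduct 17 (not isolated), via tertiary acetate 18 (not isolated)
Conditions: LiN(iPr)2, THF, −78 °C; 16; Ac2O, −78 to 0 °C; DBU, 23 °C
Reagents that add atoms: none
Why: A directed aldol addition of the lithium enolate (C7 is the only enolisable position) to acetone, followed by acetylation and E1cB elimination (aldol condensation), should give the conjugated isopropylidene ketone, which holds the future isopropyl carbons and leaves the ketone without alpha hydrogens for the next step.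

Step 7
Reactants: 19 (2R)-2-[(1R,4Z)-1,5-dibromo-4-methylpent-4-en-1-yl]-2-methyl-5-(propan-2-ylidene)cyclopentan-1-one
Product: 21 (3aR,4R,8aR)-4-bromo-3a,7-dimethyl-1-(propan-2-ylidene)-1,2,3,3a,4,5,6,8a-octahydroazulen-8a-ol, via cyclising alkenyllithium 20 (not isolated)
Conditions: t-BuLi (2.0 equiv), THF, −78 °C; aq. NH4Cl at −78 °C
Reagents that add atoms: none
Why: Bromine–lithium exchange at the alkenyl bromide and intramolecular 1,2-addition of the alkenyllithium to the ketone (anionic cyclisation, 7-exo-trig at the carbonyl carbon) close the cycloheptene; the tether sits on the face of C10 opposite to its methyl group, so C5 should bond to C6 on that face and the new C6 hydroxyl ends cis to the methyl group (cis ring fusion).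

Step 8
Reactants: 21 (3aR,4R,8aR)-4-bromo-3a,7-dimethyl-1-(propan-2-ylidene)-1,2,3,3a,4,5,6,8a-octahydroazulen-8a-ol
Product: 23 (3aR,4R,7S,8S,8aR)-4-bromo-3a,7-dimethyl-1-(propan-2-ylidene)decahydroazulene-7,8,8a-triol, via TMEDA-bound osmate ester 22 (not isolated)
Conditions: OsO4 (1.0 equiv), TMEDA, CH2Cl2, −78 °C; aq. Na2SO3, THF, 40 °C
Reagents that add atoms: osmium tetroxide, O=[Os](=O)(=O)=O
Why: Hydrogen-bond-directed syn-dihydroxylation by the OsO4–TMEDA complex should deliver both oxygens to the C4=C5 alkene on the face of the allylic C6 hydroxyl, which is also the convex face away from the five-membered ring, setting C4 and C5 in an all-cis triol, while the tetrasubstituted isopropylidene alkene is too hindered to react at −78 °C.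

Step 9
Reactants: 23 (3aR,4R,7S,8S,8aR)-4-bromo-3a,7-dimethyl-1-(propan-2-ylidene)decahydroazulene-7,8,8a-triol
Product: 24 (3aR,4R,7S,8S,8aR)-4-bromo-7,8a-dihydroxy-3a,7-dimethyl-1-(propan-2-ylidene)decahydroazulen-8-yl methanesulfonate
Conditions: MsCl (1.1 equiv), Et3N, CH2Cl2, −20 °C
Reagents that add atoms: methanesulfonyl chloride, CS(=O)(=O)Cl
Why: Sulfonylation of an alcohol: only the single secondary hydroxyl (C5) should react with MsCl and Et3N at low temperature, the two tertiary hydroxyls being too hindered.

Step 10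
Reactants: 24 (3aR,4R,7S,8S,8aR)-4-bromo-7,8a-dihydroxy-3a,7-dimethyl-1-(propan-2-ylidene)decahydroazulen-8-yl methanesulfonate
Product: 25 (4aR,5R,8S,8aR)-5-bromo-8-hydroxy-4a,8-dimethyl-2-(propan-2-ylidene)octahydronaphthalen-1(2H)-one
Conditions: Et3Al (3 equiv), CH2Cl2, −78 to 0 °C; aq. potassium sodium tartrate
Reagents that add atoms: none
Why: After Et3Al has deprotonated both tertiary hydroxyls and activated the mesylate, the C6–C10 bond, which is antiperiplanar to the equatorial C5–OMs bond in the chair-like cis-fused conformer, shifts from C6 to C5 while C6 becomes the carbonyl carbon (semipinacol, pinacol-type rearrangement of a vicinal diol monosulfonate). The closest known reaction type is the base- or aluminium-promoted rearrangement of cis-diol monosulfonates that interconverts decalin and hydroazulene skeletons. No ring is closed by a cyclisation: the single suprafacial 1,2-shift inserts C5 between C6 and C10, so the cyclopentane grows to ring A while the cycloheptane shrinks to ring B. C5 is set by inversion (SN2-like displacement of the mesylate whose configuration came from step 8), which gives the trans ring fusion, while C10 migrates with retention and C4 is untouched. The step needs migration of C10 and not of C3 (pushed by the C4 alkoxide) or of C7: C10 is fully substituted and has the higher migratory aptitude, its shift creates a carbonyl group conjugated with the isopropylidene group, C7 is gauche to the leaving group, and the all-cis arrangement keeps both neighbouring oxygens gauche to the mesylate so that no epoxide can form.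

Step 11
Reactants: 25 (4aR,5R,8S,8aR)-5-bromo-8-hydroxy-4a,8-dimethyl-2-(propan-2-ylidene)octahydronaphthalen-1(2H)-one
Product: 27 (2S,4aR,5R,8S,8aR)-5-bromo-8-hydroxy-4a,8-dimethyl-2-(propan-2-yl)octahydronaphthalen-1(2H)-one, via silyl enol ether 26 (not isolated)
Conditions: Cu(OAc)2·H2O (5 mol %), 1,2-bis(diphenylphosphino)benzene (5 mol %), PhMe2SiH, toluene, 23 °C; Bu4NF/AcOH, THF, 0 °C
Reagents that add atoms: none
Why: Copper hydride catalysed 1,4-hydrosilylation (conjugate reduction) puts hydride on C11 and traps the enolate as its silyl ether, which prevents reduction of the ketone, and buffered fluoride cleavage should protonate C7 from the axial alpha face through a chair-like transition state so that the isopropyl group becomes equatorial (beta).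

Step 12
Reactants: 27 (2S,4aR,5R,8S,8aR)-5-bromo-8-hydroxy-4a,8-dimethyl-2-(propan-2-yl)octahydronaphthalen-1(2H)-one
Product: 28 (1S,2S,4aR,5R,8S,8aS)-5-bromo-4a,8-dimethyl-2-(propan-2-yl)decahydronaphthalene-1,8-diol
Conditions: Me4NBH(OAc)3, MeCN/AcOH, −20 °C
Reagents that add atoms: none
Why: Evans–Saksena reduction: the axial 4-hydroxyl binds the triacetoxyborohydride and delivers hydride within the molecule to the beta face of the C6 carbonyl group, which should give the anti-1,3-diol with the equatorial 6-alpha hydroxyl.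

Step 13
Reactants: 28 (1S,2S,4aR,5R,8S,8aS)-5-bromo-4a,8-dimethyl-2-(propan-2-yl)decahydronaphthalene-1,8-diol
Product: 29 (1S,2S,4aR,5R,8S,8aS)-5-bromo-8-hydroxy-4a,8-dimethyl-2-(propan-2-yl)decahydronaphthalen-1-yl acetate (the target)
Conditions: Ac2O, pyridine, DMAP (cat.), CH2Cl2, 23 °C
Reagents that add atoms: acetic anhydride, CC(=O)OC(C)=O
Why: DMAP-catalysed acylation should be selective for the secondary C6 hydroxyl over the tertiary C4 hydroxyl, which is 1,3-diaxial to the angular methyl group.

**Compound list**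

1 | 2-(2-bromoethyl)-1,3-dioxolane | BrCCC1OCCO1 | starting material
2 | propyne | CC#C | starting material
3 | [2-(1,3-dioxolan-2-yl)ethyl]magnesium bromide (not isolated) | Br[Mg]CCC1OCCO1 | intermediate
4 | [(1Z)-4-(1,3-dioxolan-2-yl)-2-methylbut-1-en-1-yl]copper (not isolated) | [Cu]/C=C(C)\CCC1OCCO1 | intermediate
5 | 2-[(3Z)-4-bromo-3-methylbut-3-en-1-yl]-1,3-dioxolane | Br/C=C(C)\CCC1OCCO1 | intermediate
6 | (4Z)-5-bromo-4-methylpent-4-enal | O=CCC/C(C)=C\Br | intermediate
7 | ethyltriphenylphosphonium iodide | CC[P+](c1ccccc1)(c1ccccc1)c1ccccc1.[I-] | starting material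
8 | ethylidenetriphenylphosphorane (not isolated) | CC=P(c1ccccc1)(c1ccccc1)c1ccccc1 | intermediate
9 | (1-iodoethyl)triphenylphosphonium iodide (not isolated) | CC(I)[P+](c1ccccc1)(c1ccccc1)c1ccccc1.[I-] | intermediate
10 | (1-iodoethylidene)triphenylphosphorane (not isolated) | CC(I)=P(c1ccccc1)(c1ccccc1)c1ccccc1 | intermediate
11 | (2Z,6Z)-7-bromo-2-iodo-6-methylhepta-2,6-diene | C/C(I)=C/CC/C(C)=C\Br | intermediate
12 | cyclobutanone | O=C1CCC1 | starting material
13 | [(2E,6Z)-7-bromo-6-methylhepta-2,6-dien-2-yl]lithium (not isolated) | C/C([Li])=C/CC/C(C)=C\Br | intermediate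
14 | 1-[(2Z,6Z)-7-bromo-6-methylhepta-2,6-dien-2-yl]cyclobutan-1-ol | C/C(=C/CC/C(C)=C\Br)C1(O)CCC1 | intermediate
15 | (2R)-2-[(1R,4Z)-1,5-dibromo-4-methylpent-4-en-1-yl]-2-methylcyclopentan-1-one | O=C1CCC[C@@]1(C)[C@H](Br)CC/C(C)=C\Br | intermediate
16 | acetone | CC(C)=O | starting material
17 | (2R)-2-[(1R,4Z)-1,5-dibromo-4-methylpent-4-en-1-yl]-5-(2-hydroxypropan-2-yl)-2-methylcyclopentan-1-one, both C5 epimers, present as its lithium alkoxide (not isolated) | O=C1C(C(C)(C)O)CC[C@@]1(C)[C@H](Br)CC/C(C)=C\Br | intermediate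
18 | 2-{(3R)-3-[(1R,4Z)-1,5-dibromo-4-methylpent-4-en-1-yl]-3-methyl-2-oxocyclopentyl}propan-2-yl acetate, both C1 epimers (not isolated) | O=C1C(C(C)(C)OC(C)=O)CC[C@@]1(C)[C@H](Br)CC/C(C)=C\Br | intermediate
19 | (2R)-2-[(1R,4Z)-1,5-dibromo-4-methylpent-4-en-1-yl]-2-methyl-5-(propan-2-ylidene)cyclopentan-1-one | O=C1C(=C(C)C)CC[C@@]1(C)[C@H](Br)CC/C(C)=C\Br | intermediate
20 | {(1Z,5R)-5-bromo-2-methyl-5-[(1R)-1-methyl-2-oxo-3-(propan-2-ylidene)cyclopentyl]pent-1-en-1-yl}lithium (not isolated) | O=C1C(=C(C)C)CC[C@@]1(C)[C@H](Br)CC/C(C)=C\[Li] | intermediate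
21 | (3aR,4R,8aR)-4-bromo-3a,7-dimethyl-1-(propan-2-ylidene)-1,2,3,3a,4,5,6,8a-octahydroazulen-8a-ol; cis-fused, with 8a-OH, 3a-CH3 and 4-Br on the same face | CC(C)=C1CC[C@@]2(C)[C@H](Br)CCC(C)=C[C@@]12O | intermediate
22 | cyclic osmate ester of 23 at O7 and O8, hexavalent osmium carrying two oxo ligands and TMEDA (not isolated) | CC(C)=C1CC[C@@]2(C)[C@H](Br)CC[C@]3(C)O[Os-2]4(=O)(=O)(O[C@@H]3[C@@]12O)[N+](C)(C)CC[N+]4(C)C | intermediate
23 | (3aR,4R,7S,8S,8aR)-4-bromo-3a,7-dimethyl-1-(propan-2-ylidene)decahydroazulene-7,8,8a-triol; the three hydroxyls are cis to one another and to the 3a-methyl | CC(C)=C1CC[C@@]2(C)[C@H](Br)CC[C@](C)(O)[C@H](O)[C@@]12O | intermediate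
24 | (3aR,4R,7S,8S,8aR)-4-bromo-7,8a-dihydroxy-3a,7-dimethyl-1-(propan-2-ylidene)decahydroazulen-8-yl methanesulfonate | CC(C)=C1CC[C@@]2(C)[C@H](Br)CC[C@](C)(O)[C@H](OS(C)(=O)=O)[C@@]12O | intermediate
25 | (4aR,5R,8S,8aR)-5-bromo-8-hydroxy-4a,8-dimethyl-2-(propan-2-ylidene)octahydronaphthalen-1(2H)-one; trans-fused, 1-beta-bromo-4-beta-hydroxyeudesm-7(11)-en-6-one | O=C1[C@@H]2[C@@](C)(CCC1=C(C)C)[C@H](Br)CC[C@]2(C)O | intermediate
26 | dimethyl(phenyl)silyl enol ether of 27 with the C6=C7 enol double bond (not isolated) | C[Si](C)(c1ccccc1)OC1=C(C(C)C)CC[C@@]2(C)[C@H](Br)CC[C@](C)(O)[C@H]12 | intermediate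
27 | (2S,4aR,5R,8S,8aR)-5-bromo-8-hydroxy-4a,8-dimethyl-2-(propan-2-yl)octahydronaphthalen-1(2H)-one | O=C1[C@@H]2[C@@](C)(CC[C@H]1C(C)C)[C@H](Br)CC[C@]2(C)O | intermediate
28 | (1S,2S,4aR,5R,8S,8aS)-5-bromo-4a,8-dimethyl-2-(propan-2-yl)decahydronaphthalene-1,8-diol | O[C@@H]1[C@@H]2[C@@](C)(CC[C@H]1C(C)C)[C@H](Br)CC[C@]2(C)O | intermediate
29 | (1S,2S,4aR,5R,8S,8aS)-5-bromo-8-hydroxy-4a,8-dimethyl-2-(propan-2-yl)decahydronaphthalen-1-yl acetate | CC(=O)O[C@@H]1[C@@H]2[C@@](C)(CC[C@H]1C(C)C)[C@H](Br)CC[C@]2(C)O | target

**Summary**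

Total step count: 13. Longest linear sequence: 13 steps (from 1 to 29).

Steps most likely to fail:

Step 5. The catalyst may discriminate poorly between the two faces of an alkene that carries only alkyl groups, so the ketone could form with low enantiomeric purity. Fallback: set out from 14 and run the known racemic ring expansion with NBS alone (CH2Cl2, 0 °C). This should still give a single relative configuration because the shift is anti and the alkene is (Z). The racemate consists of 15 and its enantiomer (2S)-2-[(1S,4Z)-1,5-dibromo-4-methylpent-4-en-1-yl]-2-methylcyclopentan-1-one F1. It is resolved by preparative chromatography on a chiral stationary phase, and the route is rejoined at 15.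

Step 10. The C4 alkoxide can push C3 toward C5 (ring contraction to an acetyl-substituted hydrindane), and the product aluminium aldolate can undergo retro-aldol cleavage; either process would divert material from the C10 shift. Fallback: set out from 24 and silylate the more accessible tertiary C4 hydroxyl (Et3SiOTf, 2,6-lutidine, CH2Cl2, −78 °C) to give (3aR,4R,7S,8R,8aR)-4-bromo-8a-hydroxy-3a,7-dimethyl-1-(propan-2-ylidene)-7-[(triethylsilyl)oxy]decahydroazulen-8-yl methanesulfonate F2, in which only the C6 hydroxyl can push. Et2AlCl (CH2Cl2, −78 °C) should then give (4aR,5R,8S,8aR)-5-bromo-4a,8-dimethyl-2-(propan-2-ylidene)-8-[(triethylsilyl)oxy]octahydronaphthalen-1(2H)-one F3. HF·pyridine (THF, 0 °C) removes the silyl group and returns to the route at 25.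

Step 7. t-BuLi may attack the enone carbonyl group or the secondary C–Br bond before bromine–lithium exchange at the alkenyl bromide is complete, or it may abstract a proton from the isopropylidene methyl groups. Fallback: set out from 19 and close the ring under Nozaki–Hiyama–Kishi conditions (CrCl2, NiCl2 (cat.), DMSO, 50 °C, high dilution). The alkenylchromium species formed at the alkenyl C–Br bond tolerates the ketone and the alkyl bromide and should add to C6 from the same tethered face. The route is rejoined at 21 and no new compound is made on the way (F0).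

**Further compounds**

F1 | step 5 | (2S)-2-[(1S,4Z)-1,5-dibromo-4-methylpent-4-en-1-yl]-2-methylcyclopentan-1-one | O=C1CCC[C@]1(C)[C@@H](Br)CC/C(C)=C\Br
F2 | step 10 | (3aR,4R,7S,8R,8aR)-4-bromo-8a-hydroxy-3a,7-dimethyl-1-(propan-2-ylidene)-7-[(triethylsilyl)oxy]decahydroazulen-8-yl methanesulfonate | CC(C)=C1CC[C@@]2(C)[C@H](Br)CC[C@](C)(O[Si](CC)(CC)CC)[C@H](OS(C)(=O)=O)[C@@]12O
F3 | step 10 | (4aR,5R,8S,8aR)-5-bromo-4a,8-dimethyl-2-(propan-2-ylidene)-8-[(triethylsilyl)oxy]octahydronaphthalen-1(2H)-one | O=C1[C@@H]2[C@@](C)(CCC1=C(C)C)[C@H](Br)CC[C@]2(C)O[Si](CC)(CC)CC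
F0 | step 7 | none | none
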